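Readings and results were computed for substances that don't exist; noise was put on by code.

Amounts first. At 120 min the eta flask holds 5.6 % of its substrate and 18.7 % as product, so 75.7 % has left by another way. Substrate is the limiting reagent, so it is the one I keep the books on.

| flask | substrate | coupling partner | remark | time |
|---|---|---|---|---|
| eta | 0.050 M | 1 equiv | run made earlier |  |
| theta | 0.034 M | 1 equiv | run made earlier |  |
| gamma | 0.075 M | 1 equiv | run made earlier |  |
| epsilon | 0.050 M | 0.50 equiv | run made earlier |  |
| maple | 0.050 M (fed, over 2.5 h) | 1.00 equiv | all else is in the flask from the start; the feed brings no volume worth counting | 3.0 h |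
| alder | 0.050 M | 1.00 equiv | everything together at the start | 3.0 h |
| elm | 0.050 M | 1.00 equiv (in portions, 5, over 2.5 h) | first portion at the start, last at 2.5 h | 3.0 h |
| oak | 0.050 M | 1.00 equiv (fed, over 15 min) | all else is in the flask from the start; the feed brings no volume worth counting | 3.0 h |
| cedar | 0.050 M | 1.00 equiv (fed, over 2.5 h) | all else is in the flask from the start; the feed brings no volume worth counting | 3.0 h |

eta run (percent of the substrate charged)

| time / min | product / % | substrate / % |
|---|---|---|
| 10.0 | 4.5 | 51.7 |
| 25.0 | 8.0 | 30.3 |
| 50.0 | 12.5 | 17.3 |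
| 80.0 | 14.9 | 11.2 |
| 120 | 18.7 | 5.6 |

theta run (percent of the substrate charged)

| time / h | product / % | substrate / % |
|---|---|---|
| 0.500 | 7.4 | 36.5 |
| 1.00 | 10.4 | 21.2 |
| 1.33 | 12.2 | 15.8 |
| 2.00 | 16.5 | 13.0 |
| 2.50 | 16.7 | 10.1 |

gamma run (percent of the substrate charged)

| time / h | product / % | substrate / % |
|---|---|---|
| 0.200 | 8.0 | 38.0 |
| 0.667 | 12.2 | 15.1 |
| 1.00 | 16.2 | 10.2 |
| 1.50 | 17.4 | 4.4 |
| 2.50 | 18.7 | 3.1 |

epsilon run (percent of the substrate charged)

| time / h | product / % | substrate / % |
|---|---|---|
| 0.500 | 4.7 | 27.0 |
| 1.00 | 7.2 | 16.0 |
| 1.33 | 9.5 | 14.5 |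
| 2.00 | 10.4 | 7.7 |
| 2.50 | 12.1 | 6.4 |

(scatter of a reading: 1 percentage point)

* the flask with the highest amount of product, in percent of the substrate charged ("all alike" if they lie within 1.5 percentage points) (maple / alder / elm / oak / cedar / all alike)
* final product, as a percentage of the substrate charged, in maple
* final product, as a percentage of the substrate charged, in alder
* final product, as a percentage of the substrate charged, in elm
* final product, as a percentage of the substrate charged, in oak
* final product, as a percentage of the substrate charged, in cedar



The other way goes on with less partner: with 0.50 equiv the epsilon flask reads 7.7 % substrate at 2.00 h, close to eta's 5.6 %, while product drops to 10.4 %. One over substrate, less one, grows in step with time, at a loss pace of 5.74 h⁻¹ in eta. Gamma, at 0.075 M, gives 8.80 h⁻¹, so the pace follows concentration and the loss goes with the square of substrate.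

Product is the entry I can steer, so I count its turnovers. I integrate substrate over time into substrate-hours, and define the capture rate, the product made per hour for each unit of substrate and of partner, both as fractions of the charge at 0.050 M. Eta has 0.440 h of substrate-hours and its partner averages 90.6 %, so

capture rate = 0.469 h⁻¹

I expect maple's feed to hold substrate near a level of 26.4 %, where feed meets loss. At that level I reckon the product share per unit of loss at 0.309, against 0.0817 at full charge.

Where partner is fed, I weight the substrate-hours by the partner present:

alder: 0.506 h gives 21.2 %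
maple: 0.638 h gives 26.0 %
oak: 0.417 h gives 17.8 %
elm: 0.198 h gives 9.30 %
cedar: 0.171 h gives 8.02 %

So I put maple first.

The forecast names maple, with 25 % for maple, 20.5 % for alder, 8.5 % for elm, 17.5 % for oak and 7.5 % for cedar, lower than mine on maple, and says “Feeding substrate slowly wins”.

The flasks give 23.2 % in maple, 19.8 % in alder, 9.25 % in elm, 17.5 % in oak and 8.28 % in cedar, so maple leads.

    substrate ⇌ reactive form (K = 0.150, k = 0.00140 s⁻¹)
    coupling partner + reactive form → product (k = 0.0180 M⁻¹ s⁻¹)
    2 substrate → homo dimer (k = 0.0130 M⁻¹ s⁻¹)

Maple's books close at 3.00 h with 14.6 % substrate, 23.2 % product, 2.09 % reactive form and 60.2 % homo dimer. Maple ends below my 26.0 %. From 1.50 h to 2.50 h, maple's substrate goes from 24.0 % to 25.4 % and its partner from 89.8 % to 80.3 %, so the capture rate, on the means of these two moments, gives 9.85 % of product; maple's product rises by 9.5 percentage points.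

For the neighbour of cedar with 0.250 equiv of partner, I scale cedar's weighted substrate-hours by that charge, so the capture rate gives 2.00 %. That neighbour flask gives 2.42 %.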